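The earlier runs and the new flask were generated by integration with constants of no real substance, and the scatter is random.

Temperature is what separates the flasks west, north-east and north, and each gets the same charge; the question is what heat buys in 10 min.

| flask | left-handed substrate | right-handed substrate | coupling partner | free catalyst | impurity | temperature | remark | time |
|---|---|---|---|---|---|---|---|---|
| Saturday's | 0.071 M | 0.071 M | 0.071 M (in portions, 4) | 0.17 mM | 65 µM | 10 °C | run made earlier; portions every 2.5 min |  |
| Thursday's | 0.071 M | 0.071 M | 0.071 M (in portions, 4) | 0.70 mM | 65 µM | 43 °C | run made earlier; portions every 2.5 min |  |
| west | 0.071 M | 0.071 M | 0.0710 M (in portions, 4) | 0.35 mM | 65 µM | 25 °C | the portions of coupling partner follow each other after 2.5 min, the first at the start | 10 min |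
| north-east | 0.071 M | 0.071 M | 0.0710 M (in portions, 4) | 0.35 mM | 65 µM | −5 °C | the portions of coupling partner follow each other after 2.5 min, the first at the start | 10 min |
| north | 0.071 M | 0.071 M | 0.0710 M (in portions, 4) | 0.35 mM | 65 µM | 55 °C | the portions of coupling partner follow each other after 2.5 min, the first at the start | 10 min |

| run | time / min | left-handed product / % | left-handed substrate / % |
|---|---|---|---|
| Saturday's | 1.00 | 0.5 | 50.0 |
| Saturday's | 2.00 | 1.0 | 49.4 |
| Saturday's | 3.00 | 0 | 48.8 |
| Saturday's | 6.00 | 1.7 | 47.1 |
| Saturday's | 12.0 | 5.2 | 44.1 |
| Thursday's | 0.500 | 4.1 | 46.8 |
| Thursday's | 1.00 | 5.6 | 44.9 |
| Thursday's | 1.50 | 7.4 | 42.6 |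
| Thursday's | 2.00 | 8.3 | 43.4 |
| Thursday's | 2.50 | 8.8 | 39.5 |

(each reading ± 1 percentage point)

- the flask that comes out highest in amount of left-handed product, in percent of the left-handed substrate and right-handed substrate together charged, or "all alike" when all lie within 1.5 percentage points (west / north-east / north / all alike)
- left-handed product at the end, in percent of the left-handed substrate and right-handed substrate together charged, west
- left-handed product at the end, in percent of the left-handed substrate and right-handed substrate together charged, north-east
- left-handed product at the end, in percent of the left-handed substrate and right-handed substrate together charged, north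

- free catalyst is single-handed; left-handed substrate and right-handed substrate are mirror images of each other, charged as a racemate, each of them at the stated concentration

In the first instants I let the impurity take free catalyst one for one, which is my assumption, not a reading. Then [working catalyst] is 0.285 mM in each flask: free catalyst charged minus impurity charged. Saturday's run had 0.105 mM and Thursday's 0.635 mM. I take the early rate as first order in this concentration.

Saturday's run read 5.2% of left-handed product after 12.0 min, and Thursday's 4.1% after 0.500 min, a reading whose scatter is a quarter of it. Per working catalyst, Thursday's rate is 3.13 times Saturday's. West lies near the middle of those two temperatures, so I take the geometric mean of the two rates, and that rate held for 10 min gives west 20.8%.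

In the middle of the run, coupling partner arrives in portions worth 12.5% each, so west needs more than its first portion. Towards the end the left-handed substrate thins, so I commit to somewhat under that figure for west. Thursday's run gained 1.4 percentage points in its last minute, after 4.1% in its first 0.500 min. The rise in Thursday's run slows, so I do not scale north by its rate.

The forecast names north as highest, with 17% for west, 6.5% for north-east and 24% for north. It reads Thursday's levelling as the first portion used up, “though catalyst death can't be excluded”.

The flasks give 18.0% for west, 5.79% for north-east and 24.4% for north, so north is highest and the forecast holds.

    coupling partner + free catalyst + left-handed substrate → free catalyst + left-handed product (k = 100 /M²/s, Ea = 38.0 kJ/mol)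
    coupling partner + free catalyst + right-handed substrate → free catalyst + right-handed product (k = 3.90 /M²/s, Ea = 43.0 kJ/mol)
    coupling partner + free catalyst → spent catalyst A (k = 0.0220 /M/s, Ea = 52.0 kJ/mol)
    free catalyst + impurity → spent catalyst B (k = 24000 /M/s, Ea = 37.0 kJ/mol)
    (constants at 25 °C)

North also holds right-handed product, 1.54% at 10.0 min, and the step that makes it makes no difference to the left-handed product of north. Spent catalyst B stands at 18.6% of the catalyst in north, the share 18.6% that working catalyst implies. The neighbouring flask is north with 1.6 × 10⁻⁴ M of impurity, so its working catalyst is 0.190 mM, and 45.7% of the catalyst should go to spent catalyst B; that form stands at 45.7% in the neighbour. Scaling the left-handed product of north by working catalyst gives the neighbour 16.3%. The neighbour ends at 18.8% of left-handed product, with 4.67% of free catalyst remaining.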